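Numbering: the catechin part carries flavan numbering (O1, C2, C3, C4, C4a, C5 to C8, C8a). Ring A is the benzo ring, ring B the catechol, ring C the pyran and ring D the acylphloroglucinol. Compound numbers 1 to 28 are those of the list after the steps.

## Analysis of the target

Pilosanol B (28) is a (2R,3S)-flavan-3-ol of the catechin type whose ring A carbon C8 is joined through one methylene carbon to a fully substituted ring D. Ring D carries an isobutyryl group, a C-methyl group, one methyl ether and two free phenols, with the methyl ether lying between the C-methyl and the acyl carbon. The only stereocentres are C2 (R) and C3 (S); they are adjacent and trans on ring C, which corresponds to an anti 1,2-dioxygenated open chain. The sensitive parts are the six phenols (one catechol), the benzylic C2–O1 bond, which can ionise once ring B carries a free para hydroxyl, and the electron-rich diarylmethane bridge. The synthesis is hard because ring D must be attached at C8 and not at the equally nucleophilic C6, and because the trans pair C2/C3 must be made as one enantiomer without passing through a benzylic cation at C2. In addition, one ring D oxygen must be told apart from the other two, and because its methyl ether must survive, every other oxygen needs a group that leaves by hydrogenolysis. The route rests on one feature of ring A: C8a and C8 are neighbours, C8a bears O1 and C8 bears the bridge carbon, the C7 oxygen flanks C8 and the C4a alkyl carbon flanks C8a. This is the pattern left when an aryne across C8–C8a takes up a tethered oxygen nucleophile and then a carbon electrophile.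

## Retrosynthetic reasoning

The seven O–benzyl bonds are cut first, so 28 comes from the hepta-benzyl ether 27 by hydrogenolysis. Benzyl is the only choice that leaves the ring D methyl ether intact, and it keeps every phenol masked until the last step.

The bridge CH2 of 27 is traced to the carbinol 26 by removing one C–O bond. The C8–C bridge bond is most easily made by adding an aryl metal to an aldehyde, and a doubly benzylic hydroxyl flanked by electron-rich rings is easy to reduce away.

In 26 the bonds O1–C8a and C8–C(bridge) are cut together. Both sit on adjacent ring A carbons, so the retron is the aryne 24. Its internal nucleophile is the C2 alkoxide and its external electrophile is the ring D aldehyde 22. The aryne comes from the bromo aryl magnesium 23, and that from the bromo iodo alcohol 16. Cutting here gives a convergent union of two halves of similar size, settles C8 against C6 by construction, and closes ring C without touching C2 or C3. The forward step must generate 24, let the alkoxide close the six-membered ring to give the aryl magnesium 25, and add 25 to 22.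

The carbinol centre of 16 (future C2) is disconnected at its C–H bond to ketone 15. A neighbouring benzyloxy group at the future C3 allows chelation-controlled hydride delivery, which gives the anti relationship that becomes 2,3-trans.

Ketone 15 is cut between the carbonyl carbon and ring B, giving the Weinreb amide 12 and the aryl Grignard reagent 14 made from bromide 13. This brings ring B in as a cheap nucleophile and stops cleanly at the ketone.

Amide 12 comes from the imide 11, which is cut at the future C3–C4 bond into the glycolate imide 10 and the benzylic bromide 7. An auxiliary-controlled alkylation sets the C3 configuration absolutely. Imide 10 comes from the auxiliary 8 and the acid chloride 9.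

Bromide 7 is traced through alcohol 6 and aldehyde 5 to aldehyde 4, bromide 3 and the diol 1, which takes up two equivalents of benzyl bromide 2. The ring A pattern (carbon, bromine, iodine on three neighbouring positions) is built by two electrophilic substitutions, each directed para to a benzyloxy group.

Aldehyde 22 is traced through phenol 21 and the dibenzyl ether 20 to the acylphloroglucinol 19, and 19 to 17 and 18; the two benzyl groups of 20 again come from 2. Acylating the symmetrical 17 can give only one product. The oxygen wedged between methyl and acyl is then the last to be alkylated, so it can be kept for the methyl ether, and it also activates the last free ring carbon for formylation.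

## Alternatives that were turned down

Alternative 1: Ring D is disconnected at two of its own bonds, C(Me)–C(OMe) and C(OH)–C(acyl), and built on a flavan that already carries the C8 methylene. In the forward step the bis-silyloxy diene A2 adds the push-pull alkynone A3 in an Alder–Rickert sequence: (4+2) addition, then loss of the saturated two-carbon bridge as an alkene, giving arene A1. In its favour, the polarities match, since the nucleophilic methyl-bearing diene terminus meets the alkyne carbon β to the ketone. The methyl ether is also distinct from the two silylated phenols from the outset, and on this point it is stronger than the chosen route, which depends on a site-selective benzylation (step 12). Against it, A3 is a donor-deactivated dienophile and both termini of A2 are fully substituted, so the cycloaddition needs high temperature while labile silyl enol ethers are present. A2 itself has to be assembled by a C-alkylation that joins its six-membered ring to the C8 methylene of the flavan, followed by a regiodefined double enol silylation. The alternative also says nothing about how ring C, the two stereocentres or the choice of C8 over C6 are obtained, so the chiral flavan must be made or bought first and carried through a long linear sequence. The chosen strategy instead forms O1–C8a and the C8–bridge bond in one operation from two simple halves.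

Alternative 2: Ring C is disconnected at O1–C2 and C3–C4, with a formyl group on C3 as a relay carbon. Under iminium-enamine catalysis by a chiral secondary amine, the phenol of salicylaldehyde A5 adds to the β-carbon of enal A6, and the resulting enamine condenses with the ring A aldehyde, giving chromene aldehyde A4. In its favour, C2 is set catalytically and the two halves are joined as ring C closes. This is more economical than the stoichiometric auxiliary and the chelation-controlled reduction of steps 6 to 10. Against it, A4 has a carbon where the C3 oxygen should be and no C3 stereocentre. Exchanging formyl for hydroxyl requires oxidative degradation through a C3 carbonyl stage, where C2 is benzylic and α to a ketone and epimerises easily, and hydride reduction at that stage tends to give the 2,3-cis alcohol. The oxa-Michael addition is also reversible for electron-rich 2-aryl chromenes, which erodes enantiopurity, and the phenol of A5 is hindered by the ortho ring D benzyl group. Making A5 also brings back the problem of joining ring D to the correct ring A carbon. The chosen strategy sets both centres in the open chain by reliable methods and never places a carbonyl next to C2.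

Alternative 3: Ring D is disconnected at three bonds, C(OH)–C(CH2), C(OSi)–C(Me) and C(OH)–C(H), and grown from an alkyne on the C8 methylene. On heating, cyclobutenone A8 opens to a vinylketene, which adds the silyloxyalkyne A9 in a (2+2) sense. Four-electron opening and six-electron closure then give phenol A7. In its favour, the benzannulation gives a methyl ether, a free phenol and a silyl ether on three defined carbons under neutral conditions. This solves oxygen differentiation better than step 12 of the chosen route. Against it, A7 lacks the isobutyryl group, and a late acylation must compete with C6 of ring A and with ring B, in a molecule whose benzyl ethers do not tolerate strong Lewis acids. A9 is a sensitive ynol ether and requires a several-step homologation at C8 of a preformed chiral flavan. As in alternative 1, the flavan, its stereocentres and the C8 selectivity are presupposed. The chosen strategy brings the complete ring D in with the acyl group in place and spends its risk on a single ring-forming step.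

Key step: step 15

Remark on the chemistry: the carbinol centre of 26 is formed without control and both epimers are carried on, since step 16 removes that centre.

## Route

Step 1
Reactants: 1 5-bromobenzene-1,3-diol; 2 benzyl bromide
Product: 3 1,3-bis(benzyloxy)-5-bromobenzene
Conditions: 2 (2.2 equiv), K2CO3, DMF, 60 °C
Reagents that add atoms: benzyl bromide (second equivalent of 2) BrCc1ccccc1
Why: Double Williamson ether synthesis; each of the two unhindered phenols takes up one equivalent of 2, and benzyl is used on ring A because the ring D methyl ether must survive the final deprotection, which therefore has to be a hydrogenolysis.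

Step 2
Reactants: 3 1,3-bis(benzyloxy)-5-bromobenzene
Product: 4 2,4-bis(benzyloxy)-6-bromobenzaldehyde
Conditions: POCl3, DMF, 0 to 90 °C; then aq. NaOAc
Reagents that add atoms: N,N-dimethylformamide CN(C)C=O; water O
Why: Vilsmeier–Haack formylation; the chloroiminium ion enters para to one benzyloxy group and ortho to the other, next to bromine, because the carbon between the two benzyloxy groups is the more shielded activated position, and aryl benzyl ethers and the bromide are inert to the reagent.

Step 3
Reactants: 4 2,4-bis(benzyloxy)-6-bromobenzaldehyde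
Product: 5 4,6-bis(benzyloxy)-2-bromo-3-iodobenzaldehyde
Conditions: N-iodosuccinimide, CF3CO2H (cat.), MeCN, rt
Reagents that add atoms: N-iodosuccinimide O=C1CCC(=O)N1I
Why: Electrophilic aromatic iodination; the free carbon para to one benzyloxy group and ortho to the other should be attacked in preference to the carbon squeezed between two benzyloxy groups, which puts iodine next to bromine as the aryne precursor requires, and the aldehyde deactivates the ring against a second iodination.

Step 4
Reactants: 5 4,6-bis(benzyloxy)-2-bromo-3-iodobenzaldehyde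
Product: 6 [4,6-bis(benzyloxy)-2-bromo-3-iodophenyl]methanol
Conditions: NaBH4, THF/MeOH, 0 °C
Reagents that add atoms: none
Why: Borohydride reduction of an aromatic aldehyde; aryl halides and benzyl ethers are untouched.

Step 5
Reactants: 6 [4,6-bis(benzyloxy)-2-bromo-3-iodophenyl]methanol
Product: 7 4,6-bis(benzyloxy)-2-bromo-3-iodobenzyl bromide
Conditions: CBr4, PPh3, CH2Cl2, 0 °C
Reagents that add atoms: carbon tetrabromide BrC(Br)(Br)Br
Why: Appel bromination under neutral conditions, chosen because the electron-rich benzylic bromide is sensitive to acid; 7 is used at once in step 7.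

Step 6
Reactants: 8 (R)-4-benzyl-1,3-oxazolidin-2-one; 9 (benzyloxy)acetyl chloride
Product: 10 (R)-4-benzyl-3-[(benzyloxy)acetyl]-1,3-oxazolidin-2-one
Conditions: n-BuLi, THF, −78 °C; then 9, −78 to 0 °C
Reagents that add atoms: none
Why: N-acylation of the lithiated oxazolidinone with an acid chloride, the standard entry to an auxiliary-bound glycolate.

Step 7
Reactants: 10 (R)-4-benzyl-3-[(benzyloxy)acetyl]-1,3-oxazolidin-2-one; 7 4,6-bis(benzyloxy)-2-bromo-3-iodobenzyl bromide
Product: 11 (R)-4-benzyl-3-[(2S)-2-(benzyloxy)-3-[4,6-bis(benzyloxy)-2-bromo-3-iodophenyl]propanoyl]-1,3-oxazolidin-2-one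
Conditions: NaN(SiMe3)2, THF, −78 °C; then 7, −78 to −45 °C
Reagents that add atoms: none
Why: Evans alkylation of a glycolate imide; the chelated Z sodium enolate is shielded on one face by the benzyl group of the (R)-auxiliary, so the benzylic bromide adds to the opposite face and sets the (S) centre that becomes C3, and the activated benzylic halide reacts below the temperature at which the enolate decomposes.

Step 8
Reactants: 11 (R)-4-benzyl-3-[(2S)-2-(benzyloxy)-3-[4,6-bis(benzyloxy)-2-bromo-3-iodophenyl]propanoyl]-1,3-oxazolidin-2-one
Product: 12 (2S)-2-(benzyloxy)-3-[4,6-bis(benzyloxy)-2-bromo-3-iodophenyl]-N-methoxy-N-methylpropanamide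
Conditions: MeNHOMe·HCl, AlMe3, CH2Cl2, −20 to 0 °C
Reagents that add atoms: N,O-dimethylhydroxylamine hydrochloride CNOC.Cl
Why: Aluminium amide transamination of the imide to the Weinreb amide; the α-benzyloxy oxygen and the exocyclic carbonyl chelate aluminium and direct attack to the exocyclic carbonyl, the auxiliary is released intact and the α centre is not enolised.

Step 9
Reactants: 12 (2S)-2-(benzyloxy)-3-[4,6-bis(benzyloxy)-2-bromo-3-iodophenyl]-N-methoxy-N-methylpropanamide; 13 4-bromo-1,2-bis(benzyloxy)benzene
Product: 15 (2S)-2-(benzyloxy)-1-[3,4-bis(benzyloxy)phenyl]-3-[4,6-bis(benzyloxy)-2-bromo-3-iodophenyl]propan-1-one, via 3,4-bis(benzyloxy)phenylmagnesium bromide 14 (not isolated)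
Conditions: Mg, THF, rt (13 to 14); then 12, THF, −20 to 0 °C; aq. NH4Cl
Reagents that add atoms: none
Why: Weinreb ketone synthesis; the aryl Grignard reagent adds once because the chelated tetrahedral intermediate survives until work-up, and at or below 0 °C addition to the activated α-alkoxy amide should be much faster than iodine-magnesium exchange between an aryl Grignard reagent and the ring A iodide.

Step 10
Reactants: 15 (2S)-2-(benzyloxy)-1-[3,4-bis(benzyloxy)phenyl]-3-[4,6-bis(benzyloxy)-2-bromo-3-iodophenyl]propan-1-one
Product: 16 (1R,2S)-2-(benzyloxy)-1-[3,4-bis(benzyloxy)phenyl]-3-[4,6-bis(benzyloxy)-2-bromo-3-iodophenyl]propan-1-ol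
Conditions: Zn(BH4)2, Et2O, −30 to 0 °C
Reagents that add atoms: none
Why: Chelation-controlled ketone reduction; zinc bridges the carbonyl oxygen and the α-benzyloxy oxygen and hydride enters from the face of the five-membered chelate opposite the arylmethyl group, giving the anti (1R,2S) alcohol whose carbinol carbon becomes C2.

Step 11
Reactants: 17 2,4,6-trihydroxytoluene; 18 isobutyryl chloride
Product: 19 2-methyl-1-(2,4,6-trihydroxy-3-methylphenyl)propan-1-one
Conditions: AlCl3, PhNO2, rt to 60 °C
Reagents that add atoms: none
Why: Friedel–Crafts acylation of a phloroglucinol; the two free ring carbons of 17 are equivalent by symmetry, so only one C-acyl product can form, and the first acyl group deactivates the ring towards a second.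

Step 12
Reactants: 19 2-methyl-1-(2,4,6-trihydroxy-3-methylphenyl)propan-1-one; 2 benzyl bromide
Product: 20 1-[4,6-bis(benzyloxy)-2-hydroxy-3-methylphenyl]-2-methylpropan-1-one
Conditions: 2 (2.1 equiv), K2CO3, acetone, reflux
Reagents that add atoms: benzyl bromide (second equivalent of 2) BrCc1ccccc1
Why: Site-selective double Williamson etherification with two equivalents of 2; the hydroxyl para to the ketone is the most acidic and reacts first, and of the two chelated ortho hydroxyls the one beside the ring hydrogen should take the second benzyl group in preference to the one wedged between the C-methyl group and the carbonyl, which stays hydrogen-bonded to the ketone.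

Step 13
Reactants: 20 1-[4,6-bis(benzyloxy)-2-hydroxy-3-methylphenyl]-2-methylpropan-1-one
Product: 21 2,6-bis(benzyloxy)-4-hydroxy-3-methyl-5-(2-methylpropanoyl)benzaldehyde
Conditions: POCl3, DMF, MeCN, 0 to 40 °C; then aq. NaOAc
Reagents that add atoms: N,N-dimethylformamide CN(C)C=O; water O
Why: Vilsmeier–Haack formylation of a phenol; the only free ring carbon lies para to the free hydroxyl and ortho to both benzyloxy groups and is strongly activated, while the hindered isopropyl ketone with its single α-hydrogen should enolise too slowly to compete for the chloroiminium ion.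

Step 14
Reactants: 21 2,6-bis(benzyloxy)-4-hydroxy-3-methyl-5-(2-methylpropanoyl)benzaldehyde
Product: 22 2,6-bis(benzyloxy)-4-methoxy-3-methyl-5-(2-methylpropanoyl)benzaldehyde
Conditions: MeI, K2CO3, DMF, 40 °C
Reagents that add atoms: iodomethane CI
Why: Williamson methylation of the remaining phenol, acidified by the para formyl and ortho acyl groups; this fixes the methyl ether between the C-methyl and the isobutyryl group.

Step 15
Reactants: 16 (1R,2S)-2-(benzyloxy)-1-[3,4-bis(benzyloxy)phenyl]-3-[4,6-bis(benzyloxy)-2-bromo-3-iodophenyl]propan-1-ol; 22 2,6-bis(benzyloxy)-4-methoxy-3-methyl-5-(2-methylpropanoyl)benzaldehyde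
Product: 26 [2,6-bis(benzyloxy)-4-methoxy-3-methyl-5-(2-methylpropanoyl)phenyl]{(2R,3S)-3,5,7-tris(benzyloxy)-2-[3,4-bis(benzyloxy)phenyl]chroman-8-yl}methanol (both carbinol epimers), via bromoaryl magnesium alkoxide 23 (not isolated), via aryne alkoxide 24 (not isolated), via C8-magnesiated chroman 25 (not isolated)
Conditions: iPrMgCl·LiCl (2.0 equiv), THF (high dilution), −40 °C; then warm to 40 °C; then 22, 0 °C to rt; aq. NH4Cl
Reagents that add atoms: none
Why: Proposed new method: each event has a known counterpart (aryne formation from an ortho-halo aryl magnesium, intramolecular alkoxide addition to an aryne giving a chroman, and addition of a magnesium nucleophile to an aryne followed by trapping of the new aryl magnesium with an electrophile), but their union in one flask with a magnesium alkoxide as internal nucleophile and an aldehyde as terminating electrophile is not established, the closest known reaction type being the magnesium-mediated two-component difunctionalisation of arynes. The first equivalent of iPrMgCl·LiCl deprotonates the hydroxyl and the second exchanges the iodine at C8, the most reactive carbon-halogen bond, to give 23, which on warming loses MgBrCl across C8–C8a to give aryne 24. The C2 alkoxide then adds to C8a in a 6-exo-dig anionic closure of ring C, and the charge appears at C8 as the aryl magnesium 25. Regiochemistry is secured twice: the three-atom tether can reach only C8a, and the C7 benzyloxy group beside C8 stabilises the developing carbanion inductively, as in other 3-alkoxyarynes. 25 is an ordinary if hindered aryl magnesium and should add to the aldehyde of 22 in preference to its doubly ortho-substituted, twisted isopropyl ketone. No bond to C2 or C3 is made or broken, so the anti relationship of 16 is carried unchanged into the 2,3-trans relationship of ring C; the new carbinol centre is formed without control and is removed in step 16. The selectivity the step needs is capture of the aryne by the internal alkoxide before any other nucleophile, which is served by high dilution, by the absence of excess Grignard reagent and by LiCl, which breaks up alkoxide aggregates.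

Step 16
Reactants: 26 [2,6-bis(benzyloxy)-4-methoxy-3-methyl-5-(2-methylpropanoyl)phenyl]{(2R,3S)-3,5,7-tris(benzyloxy)-2-[3,4-bis(benzyloxy)phenyl]chroman-8-yl}methanol
Product: 27 hepta-O-benzyl pilosanol B
Conditions: Et3SiH, CF3CO2H, CH2Cl2, −20 to 0 °C
Reagents that add atoms: none
Why: Ionic hydrogenation; acid ionises the doubly benzylic carbinol to a diarylmethyl cation stabilised by the three oxygens of ring A, which triethylsilane should reduce at low temperature faster than acid can open ring C at C2 or the silane can reduce the twisted, hindered ketone; both carbinol epimers converge on one methylene compound.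

Step 17
Reactants: 27 hepta-O-benzyl pilosanol B
Product: 28 pilosanol B
Conditions: H2 (1 atm), Pd(OH)2/C, THF/MeOH, rt
Reagents that add atoms: none
Why: Hydrogenolysis of six aryl benzyl ethers and one alkyl benzyl ether; the methyl ether, the chelated aryl ketone and the C2–O1 bond are expected to be stable under neutral conditions at one atmosphere, and neither stereocentre is touched.

## Compound list

1 | 5-bromobenzene-1,3-diol | Oc1cc(O)cc(Br)c1 | starting material
2 | benzyl bromide | BrCc1ccccc1 | starting material
3 | 1,3-bis(benzyloxy)-5-bromobenzene | Brc1cc(OCc2ccccc2)cc(OCc2ccccc2)c1 | intermediate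
4 | 2,4-bis(benzyloxy)-6-bromobenzaldehyde | O=Cc1c(Br)cc(OCc2ccccc2)cc1OCc1ccccc1 | intermediate
5 | 4,6-bis(benzyloxy)-2-bromo-3-iodobenzaldehyde | O=Cc1c(Br)c(I)c(OCc2ccccc2)cc1OCc1ccccc1 | intermediate
6 | [4,6-bis(benzyloxy)-2-bromo-3-iodophenyl]methanol | OCc1c(Br)c(I)c(OCc2ccccc2)cc1OCc1ccccc1 | intermediate
7 | 4,6-bis(benzyloxy)-2-bromo-3-iodobenzyl bromide | BrCc1c(Br)c(I)c(OCc2ccccc2)cc1OCc1ccccc1 | intermediate
8 | (R)-4-benzyl-1,3-oxazolidin-2-one | O=C1OC[C@@H](Cc2ccccc2)N1 | starting material
9 | (benzyloxy)acetyl chloride | O=C(Cl)COCc1ccccc1 | starting material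
10 | (R)-4-benzyl-3-[(benzyloxy)acetyl]-1,3-oxazolidin-2-one | O=C(COCc1ccccc1)N1[C@H](Cc2ccccc2)COC1=O | intermediate
11 | (R)-4-benzyl-3-[(2S)-2-(benzyloxy)-3-[4,6-bis(benzyloxy)-2-bromo-3-iodophenyl]propanoyl]-1,3-oxazolidin-2-one | O=C([C@@H](OCc1ccccc1)Cc1c(Br)c(I)c(OCc2ccccc2)cc1OCc1ccccc1)N1[C@H](Cc2ccccc2)COC1=O | intermediate
12 | (2S)-2-(benzyloxy)-3-[4,6-bis(benzyloxy)-2-bromo-3-iodophenyl]-N-methoxy-N-methylpropanamide | CON(C)C(=O)[C@@H](OCc1ccccc1)Cc1c(Br)c(I)c(OCc2ccccc2)cc1OCc1ccccc1 | intermediate
13 | 4-bromo-1,2-bis(benzyloxy)benzene | Brc1ccc(OCc2ccccc2)c(OCc2ccccc2)c1 | starting material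
14 | 3,4-bis(benzyloxy)phenylmagnesium bromide | Br[Mg]c1ccc(OCc2ccccc2)c(OCc2ccccc2)c1 | intermediate
15 | (2S)-2-(benzyloxy)-1-[3,4-bis(benzyloxy)phenyl]-3-[4,6-bis(benzyloxy)-2-bromo-3-iodophenyl]propan-1-one | O=C(c1ccc(OCc2ccccc2)c(OCc2ccccc2)c1)[C@@H](OCc1ccccc1)Cc1c(Br)c(I)c(OCc2ccccc2)cc1OCc1ccccc1 | intermediate
16 | (1R,2S)-2-(benzyloxy)-1-[3,4-bis(benzyloxy)phenyl]-3-[4,6-bis(benzyloxy)-2-bromo-3-iodophenyl]propan-1-ol | O[C@H](c1ccc(OCc2ccccc2)c(OCc2ccccc2)c1)[C@@H](OCc1ccccc1)Cc1c(Br)c(I)c(OCc2ccccc2)cc1OCc1ccccc1 | intermediate
17 | 2,4,6-trihydroxytoluene | Cc1c(O)cc(O)cc1O | starting material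
18 | isobutyryl chloride | CC(C)C(Cl)=O | starting material
19 | 2-methyl-1-(2,4,6-trihydroxy-3-methylphenyl)propan-1-one | CC(C)C(=O)c1c(O)cc(O)c(C)c1O | intermediate
20 | 1-[4,6-bis(benzyloxy)-2-hydroxy-3-methylphenyl]-2-methylpropan-1-one | CC(C)C(=O)c1c(O)c(C)c(OCc2ccccc2)cc1OCc1ccccc1 | intermediate
21 | 2,6-bis(benzyloxy)-4-hydroxy-3-methyl-5-(2-methylpropanoyl)benzaldehyde | CC(C)C(=O)c1c(O)c(C)c(OCc2ccccc2)c(C=O)c1OCc1ccccc1 | intermediate
22 | 2,6-bis(benzyloxy)-4-methoxy-3-methyl-5-(2-methylpropanoyl)benzaldehyde | COc1c(C)c(OCc2ccccc2)c(C=O)c(OCc2ccccc2)c1C(=O)C(C)C | intermediate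
23 | chloromagnesium (1R,2S)-2-(benzyloxy)-1-[3,4-bis(benzyloxy)phenyl]-3-[4,6-bis(benzyloxy)-2-bromo-3-(chloromagnesio)phenyl]propan-1-olate | Cl[Mg]O[C@H](c1ccc(OCc2ccccc2)c(OCc2ccccc2)c1)[C@@H](OCc1ccccc1)Cc1c(Br)c([Mg]Cl)c(OCc2ccccc2)cc1OCc1ccccc1 | intermediate
24 | chloromagnesium (1R,2S)-2-(benzyloxy)-1-[3,4-bis(benzyloxy)phenyl]-3-[4,6-bis(benzyloxy)-2,3-didehydrophenyl]propan-1-olate (aryne across C8–C8a) | Cl[Mg]O[C@H](c1ccc(OCc2ccccc2)c(OCc2ccccc2)c1)[C@@H](OCc1ccccc1)CC1=C(OCc2ccccc2)C=C(OCc2ccccc2)C#C1 | intermediate
25 | (2R,3S)-3,5,7-tris(benzyloxy)-2-[3,4-bis(benzyloxy)phenyl]chroman-8-ylmagnesium chloride | Cl[Mg]c1c(OCc2ccccc2)cc(OCc2ccccc2)c2c1O[C@H](c1ccc(OCc3ccccc3)c(OCc3ccccc3)c1)[C@@H](OCc1ccccc1)C2 | intermediate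
26 | [2,6-bis(benzyloxy)-4-methoxy-3-methyl-5-(2-methylpropanoyl)phenyl]{(2R,3S)-3,5,7-tris(benzyloxy)-2-[3,4-bis(benzyloxy)phenyl]chroman-8-yl}methanol, both carbinol epimers | COc1c(C)c(OCc2ccccc2)c(C(O)c2c(OCc3ccccc3)cc(OCc3ccccc3)c3c2O[C@H](c2ccc(OCc4ccccc4)c(OCc4ccccc4)c2)[C@@H](OCc2ccccc2)C3)c(OCc2ccccc2)c1C(=O)C(C)C | intermediate
27 | hepta-O-benzyl pilosanol B: 1-{2,4-bis(benzyloxy)-6-methoxy-5-methyl-3-{[(2R,3S)-3,5,7-tris(benzyloxy)-2-[3,4-bis(benzyloxy)phenyl]chroman-8-yl]methyl}phenyl}-2-methylpropan-1-one | COc1c(C)c(OCc2ccccc2)c(Cc2c(OCc3ccccc3)cc(OCc3ccccc3)c3c2O[C@H](c2ccc(OCc4ccccc4)c(OCc4ccccc4)c2)[C@@H](OCc2ccccc2)C3)c(OCc2ccccc2)c1C(=O)C(C)C | intermediate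
28 | pilosanol B | COc1c(C)c(O)c(Cc2c(O)cc(O)c3c2O[C@H](c2ccc(O)c(O)c2)[C@@H](O)C3)c(O)c1C(=O)C(C)C | target

## Step count and least certain steps

Total: 17 steps. Longest linear sequence: 12 steps (steps 1 to 5, 7 to 10 and 15 to 17).

Risk at step 15 (key step, proposed new method).
- What may go wrong: the chelated bromoaryl magnesium may lose magnesium halide too slowly.
- What may go wrong: the aryne may be captured before the weakly nucleophilic, aggregated magnesium alkoxide closes ring C. The competitors are intermolecular addition of unreacted aryl magnesium and five-membered attack by the neutral C3 benzyloxy oxygen with loss of its benzyl group.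
- What may go wrong: addition of the doubly ortho-substituted aryl magnesium to the doubly ortho-substituted aldehyde may be so slow that the carbanion is only protonated on work-up.
- Fallback, by known reactions, from 16 back to 26: iodine-magnesium exchange with iPrMgCl·LiCl at −40 °C, where the ortho-bromo aryl magnesium does not yet eliminate, and protonation with MeOH gives (1R,2S)-2-(benzyloxy)-1-[3,4-bis(benzyloxy)phenyl]-3-[2,4-bis(benzyloxy)-6-bromophenyl]propan-1-ol F1. Copper-catalysed intramolecular aryl ether formation (CuI, 1,10-phenanthroline, Cs2CO3, toluene, 110 °C) closes ring C to (2R,3S)-3,5,7-tris(benzyloxy)-2-[3,4-bis(benzyloxy)phenyl]chroman F2. N-Bromosuccinimide in CH2Cl2 at low temperature brominates C8, the more accessible of the two nucleophilic ring A carbons since C6 lies between two benzyloxy groups, giving the 8-bromochroman F3. Bromine-lithium exchange with n-BuLi in THF at −78 °C and addition of aldehyde 22 then returns to 26.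

Risk at step 12.
- What may go wrong: loss of site selectivity between the two chelated hydroxyls, or C-benzylation at the free ring carbon of the ambident phenoxide.
- Fallback from 19 back to 20: exhaustive benzylation with excess 2 (K2CO3, DMF, 70 °C) gives 2-methyl-1-[2,4,6-tris(benzyloxy)-3-methylphenyl]propan-1-one F4. One equivalent of BCl3 in CH2Cl2 at −78 °C then removes a benzyl group only from an oxygen ortho to the ketone (chelation), and of the two should prefer the ether twisted out of the ring plane between methyl and acyl, returning to 20.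

Risk at step 3.
- What may go wrong: iodination at the carbon between the two benzyloxy groups, or a second iodination.
- Fallback from 3 back to 5: iodination is done first (N-iodosuccinimide, MeCN), where the two carbons para to a benzyloxy group are equivalent, giving 1,5-bis(benzyloxy)-3-bromo-2-iodobenzene F5. Vilsmeier–Haack formylation at the remaining carbon para to a benzyloxy group then returns to 5.

Risk at step 13.
- What may go wrong: slow ring formylation at a carbon flanked by two benzyloxy groups, with O-formylation or attack at the ketone taking over.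
- Fallback from 20 back to 22: methylation (MeI, K2CO3, DMF) gives 1-[4,6-bis(benzyloxy)-2-methoxy-3-methylphenyl]-2-methylpropan-1-one F6. Bromination of the only free ring carbon with N-bromosuccinimide in MeCN, a small electrophile, gives 1-[4,6-bis(benzyloxy)-5-bromo-2-methoxy-3-methylphenyl]-2-methylpropan-1-one F7. Palladium-catalysed reductive carbonylation (Pd(OAc)2, di(1-adamantyl)-n-butylphosphine, CO/H2, N,N,N',N'-tetramethylethylenediamine, toluene, 100 °C) then returns to 22.

Risk at step 8.
- What may go wrong: attack of the aluminium amide on the ring carbonyl of the hindered, α-branched imide, which opens the auxiliary instead of releasing it.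
- Fallback from 11 back to 12: hydrolysis with LiOH and H2O2 in THF/water at 0 °C gives (2S)-2-(benzyloxy)-3-[4,6-bis(benzyloxy)-2-bromo-3-iodophenyl]propanoic acid F8. This is coupled with MeNHOMe·HCl using 1-ethyl-3-(3-dimethylaminopropyl)carbodiimide hydrochloride, 1-hydroxybenzotriazole and iPr2NEt in CH2Cl2, returning to 12.

Risk at step 16.
- What may go wrong: over-reduction of the aryl ketone, acid-induced cleavage of the bridge by retro-Friedel–Crafts fragmentation, or ionisation at C2 with opening of ring C.
- Fallback from 26 directly to 28: the silane step is omitted and 26 is hydrogenated (H2, Pd(OH)2/C, THF/MeOH, trace HCl). Debenzylation gives the heptaphenolic carbinol F9, whose ortho-hydroxybenzylic C–O bond is hydrogenolysed in the same flask.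

## Further compounds

F1 | step 15 | (1R,2S)-2-(benzyloxy)-1-[3,4-bis(benzyloxy)phenyl]-3-[2,4-bis(benzyloxy)-6-bromophenyl]propan-1-ol | O[C@H](c1ccc(OCc2ccccc2)c(OCc2ccccc2)c1)[C@@H](OCc1ccccc1)Cc1c(Br)cc(OCc2ccccc2)cc1OCc1ccccc1
F2 | step 15 | (2R,3S)-3,5,7-tris(benzyloxy)-2-[3,4-bis(benzyloxy)phenyl]chroman | c1c(OCc2ccccc2)cc(OCc2ccccc2)c2c1O[C@H](c1ccc(OCc3ccccc3)c(OCc3ccccc3)c1)[C@@H](OCc1ccccc1)C2
F3 | step 15 | (2R,3S)-3,5,7-tris(benzyloxy)-2-[3,4-bis(benzyloxy)phenyl]-8-bromochroman | Brc1c(OCc2ccccc2)cc(OCc2ccccc2)c2c1O[C@H](c1ccc(OCc3ccccc3)c(OCc3ccccc3)c1)[C@@H](OCc1ccccc1)C2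
F4 | step 12 | 2-methyl-1-[2,4,6-tris(benzyloxy)-3-methylphenyl]propan-1-one | CC(C)C(=O)c1c(OCc2ccccc2)c(C)c(OCc2ccccc2)cc1OCc1ccccc1
F5 | step 3 | 1,5-bis(benzyloxy)-3-bromo-2-iodobenzene | Brc1cc(OCc2ccccc2)cc(OCc2ccccc2)c1I
F6 | step 13 | 1-[4,6-bis(benzyloxy)-2-methoxy-3-methylphenyl]-2-methylpropan-1-one | COc1c(C)c(OCc2ccccc2)cc(OCc2ccccc2)c1C(=O)C(C)C
F7 | step 13 | 1-[4,6-bis(benzyloxy)-5-bromo-2-methoxy-3-methylphenyl]-2-methylpropan-1-one | COc1c(C)c(OCc2ccccc2)c(Br)c(OCc2ccccc2)c1C(=O)C(C)C
F8 | step 8 | (2S)-2-(benzyloxy)-3-[4,6-bis(benzyloxy)-2-bromo-3-iodophenyl]propanoic acid | OC(=O)[C@@H](OCc1ccccc1)Cc1c(Br)c(I)c(OCc2ccccc2)cc1OCc1ccccc1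
F9 | step 16 | 1-{2,4-dihydroxy-3-{hydroxy[(2R,3S)-2-(3,4-dihydroxyphenyl)-3,5,7-trihydroxychroman-8-yl]methyl}-6-methoxy-5-methylphenyl}-2-methylpropan-1-one | COc1c(C)c(O)c(C(O)c2c(O)cc(O)c3c2O[C@H](c2ccc(O)c(O)c2)[C@@H](O)C3)c(O)c1C(=O)C(C)C
A1 | alternative 1 | penta-O-benzyl pilosanol B bis(trimethylsilyl) ether | COc1c(C)c(O[Si](C)(C)C)c(Cc2c(OCc3ccccc3)cc(OCc3ccccc3)c3c2O[C@H](c2ccc(OCc4ccccc4)c(OCc4ccccc4)c2)[C@@H](OCc2ccccc2)C3)c(O[Si](C)(C)C)c1C(=O)C(C)C
A2 | alternative 1 | 4-methyl-1,3-bis(trimethylsilyloxy)cyclohexa-1,3-diene carrying at C2 the {(2R,3S)-3,5,7-tris(benzyloxy)-2-[3,4-bis(benzyloxy)phenyl]chroman-8-yl}methyl group | CC1=C(O[Si](C)(C)C)C(Cc2c(OCc3ccccc3)cc(OCc3ccccc3)c3c2O[C@H](c2ccc(OCc4ccccc4)c(OCc4ccccc4)c2)[C@@H](OCc2ccccc2)C3)=C(O[Si](C)(C)C)CC1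
A3 | alternative 1 | 1-methoxy-4-methylpent-1-yn-3-one | COC#CC(=O)C(C)C
A4 | alternative 2 | (2R)-5,7-bis(benzyloxy)-2-[3,4-bis(benzyloxy)phenyl]-8-{[2,6-bis(benzyloxy)-4-methoxy-3-methyl-5-(2-methylpropanoyl)phenyl]methyl}-2H-chromene-3-carbaldehyde | COc1c(C)c(OCc2ccccc2)c(Cc2c(OCc3ccccc3)cc(OCc3ccccc3)c3c2O[C@H](c2ccc(OCc4ccccc4)c(OCc4ccccc4)c2)C(C=O)=C3)c(OCc2ccccc2)c1C(=O)C(C)C
A5 | alternative 2 | 3-{[2,6-bis(benzyloxy)-4-methoxy-3-methyl-5-(2-methylpropanoyl)phenyl]methyl}-4,6-bis(benzyloxy)-2-hydroxybenzaldehyde | COc1c(C)c(OCc2ccccc2)c(Cc2c(O)c(C=O)c(OCc3ccccc3)cc2OCc2ccccc2)c(OCc2ccccc2)c1C(=O)C(C)C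
A6 | alternative 2 | (E)-3-[3,4-bis(benzyloxy)phenyl]prop-2-enal | O=C/C=C/c1ccc(OCc2ccccc2)c(OCc2ccccc2)c1
A7 | alternative 3 | 2-{[(2R,3S)-3,5,7-tris(benzyloxy)-2-[3,4-bis(benzyloxy)phenyl]chroman-8-yl]methyl}-5-methoxy-4-methyl-3-(triisopropylsilyloxy)phenol | COc1cc(O)c(Cc2c(OCc3ccccc3)cc(OCc3ccccc3)c3c2O[C@H](c2ccc(OCc4ccccc4)c(OCc4ccccc4)c2)[C@@H](OCc2ccccc2)C3)c(O[Si](C(C)C)(C(C)C)C(C)C)c1C
A8 | alternative 3 | 3-methoxy-2-methylcyclobut-2-en-1-one | COC1=C(C)C(=O)C1
A9 | alternative 3 | (2R,3S)-3,5,7-tris(benzyloxy)-2-[3,4-bis(benzyloxy)phenyl]-8-[3-(triisopropylsilyloxy)prop-2-yn-1-yl]chroman | CC(C)[Si](OC#CCc1c(OCc2ccccc2)cc(OCc2ccccc2)c2c1O[C@H](c1ccc(OCc3ccccc3)c(OCc3ccccc3)c1)[C@@H](OCc1ccccc1)C2)(C(C)C)C(C)C
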